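At 2.0 min the flasks birch, cedar, larch, maple and alder are to be read; they differ in their charge of solid second nucleophile, so I first ask what would make that charge matter.

| flask | substrate | first nucleophile | solid second nucleophile | remark | time |
|---|---|---|---|---|---|
| delta | 0.50 mM | 1.3 equiv | 0.71 equiv | run made earlier |  |
| beta | 0.50 mM | 1.3 equiv | 2.8 equiv | run made earlier |  |
| birch | 0.50 mM | 1.30 equiv | 0.800 equiv |  | 2.0 min |
| cedar | 0.50 mM | 1.30 equiv | 1.00 equiv |  | 2.0 min |
| larch | 0.50 mM | 1.30 equiv | 1.50 equiv |  | 2.0 min |
| maple | 0.50 mM | 1.30 equiv | 2.50 equiv |  | 2.0 min |
| alder | 0.50 mM | 1.30 equiv | 4.00 equiv |  | 2.0 min |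

| run | time / s | target / % | other capture product / % |
|---|---|---|---|
| delta | 10.0 | 1 | 6 |
| delta | 12.0 | 4 | 6 |
| delta | 20.0 | 8 | 7 |
| delta | 30.0 | 8 | 11 |
| delta | 50.0 | 14 | 16 |
| delta | 60.0 | 11 | 19 |
| beta | 10.0 | 5 | 0 |
| beta | 12.0 | 3 | 4 |
| beta | 20.0 | 6 | 7 |
| beta | 30.0 | 9 | 13 |
| beta | 50.0 | 12 | 19 |
| beta | 60.0 | 19 | 19 |

(readings scatter by 1.5 percentage points)

- the numbers in the tables scatter with a standard deviation of 1.5 percentage points
- at the start none of the solid second nucleophile is in solution
- a reading or a percentage of target counts all its forms, free or not
- "hardly changes" means that all values lie within two and a half points (for a concentration: within two and a half percent of the largest)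

* share of target in all that became target or other capture product or solvolysis product or over-reaction product for birch, cedar, larch, maple, alder, in this order
* how the row runs (falls all the way / falls, then rises / hardly changes / rises all the way / rises, then falls)

Target and other capture product compete for the same substrate. The row could move if the split between them followed the solid. I write R for other capture product over target, summed over the readings at 50.0 s and 60.0 s. The response factor f is R of the richer flask over R of the poorer one. On this scale f = 1 is the symmetric case, zero order in the solid charge, and the charge ratio is full proportionality.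

Beta over delta gives f = 0.876 as a reading, each point scattering by 1.5 percentage points. A proportional response needs 3.94, and the reading stands far lower. Birch, the poorest asked flask, holds 0.800 equiv against delta's 0.71 equiv, so I commit to a flat row. But the readings stop at 60.0 s, short of the asked time, and alder holds 4.00 equiv against beta's 2.8 equiv.

The readings of delta and beta at those same two times, pooled, give target 43.4% of target plus other capture product. Solvolysis and over-reaction product were not read and enter the asked denominator, so I expect the share to lie below that, by an amount I cannot fix.

The forecast gives 40% for birch through 40% for alder, hardly changes, holding that “the solid is merely a reservoir”.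

The flasks give 13.9% for birch through 13.9% for alder: hardly changes.

    first nucleophile + intermediate → target (k = 15000 M⁻¹ s⁻¹)
    intermediate → solvolysis product (k = 23.0 s⁻¹)
    substrate → intermediate (k = 0.0230 s⁻¹)
    second nucleophile + intermediate → other capture product (k = 47000 M⁻¹ s⁻¹)
    crystals ⇌ target, rate k5*(cs5 - [target]) while solid is left; crystals form when [target] > cs5 (solubility = 0.270 mM, k = 4.50 s⁻¹)
    solid second nucleophile ⇌ second nucleophile, rate k6*(cs6 - [second nucleophile]) while solid is left; crystals form when [second nucleophile] > cs6 (solubility = 0.290 mM, k = 0.200 s⁻¹)
    first nucleophile + target → over-reaction product (k = 8.20 M⁻¹ s⁻¹)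

With R taken from the amounts at 2.00 min instead of from the readings, f of alder over birch is 1.00, and of alder over cedar 1.00, while the alder-to-birch charge ratio is 5.00. At 2.00 min birch has 0% of its solid left, with second nucleophile at 0.275 mM. In birch at 2.00 min, dissolved target is made at 0.468 of the rate at which it is used up, each step taken net. Target there stands at 13.0%, against 49.5% solvolysis product.

Readings and results are calculated with made-up constants, and the scatter is random.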